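The butenolide ring (O1, C2 lactone carbonyl, C3 methyl, C4 carboxyl, C5 alkyl) is disconnected at the O1–C2 bond. Its 5-hydroxy congener, the photooxygenation product of a 2-alkyl-4-methyl-3-furoate, opens in water to a carboxylate that holds a C5 ketone cis across the C3=C4 alkene. A ketoreductase reduces that ketone to the (S)-alcohol and mild acid closes the lactone, so one operation sets the only stereocentre and forms the ring. The precursor is the racemic tert-butyl ester lactol carrying the remote methyl ketone as a dioxolane, assembled from ω-pentadecalactone by Roskamp homologation and Feist–Benary condensation. Aqueous CF3CO2H then unmasks both acid and ketone.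

Key step: step 8

Remark: in the ring-opened form of the lactol the acyl group is cis to the free carboxyl and the two carboxyl carbons are trans (a fumarate-type alkene); because the ester carbon outranks the ketone or carbinol carbon, this geometry is E in CIP terms and is named and drawn so below.

Remark: buffer salts and the citric acid used for pH adjustment in the key step are treated as medium; the ketoreductase is taken from a screening panel and its identity is left open.

Step 1
Reactants: 1 ω-pentadecalactone; 2 N,O-dimethylhydroxylamine hydrochloride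
Product: 3 15-hydroxy-N-methoxy-N-methylpentadecanamide
Conditions: MeNH(OMe)·HCl, i-PrMgCl, THF, −20 → 0 °C; aq. NH4Cl
Reagents that add atoms: N,O-dimethylhydroxylamine hydrochloride, CNOC.Cl
Why: Weinreb amide formation: the chloromagnesium amide made from the hydroxylamine salt and i-PrMgCl opens the lactone by acyl substitution, and the resulting amide is inert to the hindered Grignard reagent at this temperature.

Step 2
Reactants: 3 15-hydroxy-N-methoxy-N-methylpentadecanamide; 4 methylmagnesium bromide
Product: 5 16-hydroxyhexadecan-2-one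
Conditions: MeMgBr (3 equiv), THF, 0 °C; aq. NH4Cl
Reagents that add atoms: methylmagnesium bromide, C[Mg]Br
Why: Weinreb ketone synthesis: after deprotonation of the hydroxyl, MeMgBr adds once to the amide and the magnesium-chelated tetrahedral intermediate persists until the quench, so the methyl ketone should form without over-addition.

Step 3
Reactants: 5 16-hydroxyhexadecan-2-one; 6 ethylene glycol
Product: 7 14-(2-methyl-1,3-dioxolan-2-yl)tetradecan-1-ol
Conditions: HOCH2CH2OH, p-TsOH·H2O (cat.), PhMe, reflux, Dean–Stark
Reagents that add atoms: ethylene glycol, OCCO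
Why: Acid-catalysed ketalisation driven by azeotropic removal of water converts the methyl ketone into its 1,3-dioxolane, the five-membered cyclic ketal being favoured over mixed ketals with the primary alcohol.

Step 4
Reactants: 7 14-(2-methyl-1,3-dioxolan-2-yl)tetradecan-1-ol
Product: 8 14-(2-methyl-1,3-dioxolan-2-yl)tetradecanal
Conditions: n-Pr4N[RuO4] (cat.), NMO, 4 Å MS, CH2Cl2, rt
Reagents that add atoms: none
Why: Ley–Griffith oxidation takes the primary alcohol to the aldehyde under neutral anhydrous conditions, which should spare the acid-labile dioxolane and stop short of the carboxylic acid.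

Step 5
Reactants: 8 14-(2-methyl-1,3-dioxolan-2-yl)tetradecanal; 9 tert-butyl diazoacetate
Product: 10 tert-butyl 16-(2-methyl-1,3-dioxolan-2-yl)-3-oxohexadecanoate
Conditions: N2CHCO2t-Bu, SnCl2 (cat.), CH2Cl2, rt
Reagents that add atoms: tert-butyl diazoacetate, CC(C)(C)OC(=O)C=[N+]=[N-]
Why: Roskamp homologation: the diazo carbon adds to the SnCl2-activated aldehyde and a 1,2-hydride shift with loss of N2 gives the β-keto ester, a reaction that is at its best with unbranched aliphatic aldehydes and is mild enough for the ketal.

Step 6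
Reactants: 10 tert-butyl 16-(2-methyl-1,3-dioxolan-2-yl)-3-oxohexadecanoate; 11 chloroacetone
Product: 13 tert-butyl 4-methyl-2-[13-(2-methyl-1,3-dioxolan-2-yl)tridecyl]furan-3-carboxylate, via hydroxydihydrofuran 12 (not isolated)
Conditions: ClCH2COCH3, pyridine, 50 °C; then PPTS (cat.), 4 Å MS, PhMe, 60 °C
Reagents that add atoms: chloroacetone, CC(=O)CCl
Why: Feist–Benary furan synthesis: the β-keto ester adds in aldol fashion to the carbonyl of chloroacetone, its enol oxygen displaces chloride (5-exo-tet) and the tertiary alcohol of 12, whose racemic stereocentre is thereby removed, is lost on mild acid-catalysed aromatisation, a bond order that places methyl on C4 and leaves C5 unsubstituted.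

Step 7
Reactants: 13 tert-butyl 4-methyl-2-[13-(2-methyl-1,3-dioxolan-2-yl)tridecyl]furan-3-carboxylate; 14 dioxygen
Product: 16 racemic tert-butyl 2-hydroxy-4-methyl-5-oxo-2-[13-(2-methyl-1,3-dioxolan-2-yl)tridecyl]-2,5-dihydrofuran-3-carboxylate, via furan endoperoxide 15 (not isolated)
Conditions: O2, hν (visible), tetraphenylporphyrin (cat.), i-Pr2NEt, CH2Cl2, −78 °C → rt
Reagents that add atoms: dioxygen, O=O
Why: Singlet oxygen adds [4+2] across C2 and C5 of the furan and the amine then removes the single bridgehead hydrogen of 15 (Kornblum–DeLaMare fragmentation), which can only place the carbonyl at the former C5 and the hydroxyl on the alkyl-bearing carbon; the lactol carbon forms racemic, which is of no consequence because it becomes a ketone in step 8.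

Step 8
Reactants: 16 racemic tert-butyl 2-hydroxy-4-methyl-5-oxo-2-[13-(2-methyl-1,3-dioxolan-2-yl)tridecyl]-2,5-dihydrofuran-3-carboxylate
Product: 19 tert-butyl (2S)-4-methyl-5-oxo-2-[13-(2-methyl-1,3-dioxolan-2-yl)tridecyl]-2,5-dihydrofuran-3-carboxylate, via ring-opened keto acid 17 (not isolated), via (4S)-hydroxy acid 18 (not isolated)
Conditions: (S)-selective ketoreductase, NADP+ (cat.), i-PrOH (10% v/v), K2HPO4/KH2PO4 buffer pH 7, 30 °C; then aq. citric acid to pH 4.5, 0 °C, EtOAc
Reagents that add atoms: none
Why: Near neutral pH lactol 16 opens to keto carboxylate 17, the ketoreductase transfers hydride from NADPH (recycled by i-PrOH) to its C4 ketone, which is C5 of the butenolide, and brief acidification protonates 18 so that the new hydroxyl attacks the cis carboxyl carbon and expels water. The closest known reaction type is the ketoreductase reduction of γ-keto acids and esters whose hydroxy acids lactonise to enantioenriched γ-lactones. The butenolide ring closes by 5-exo-trig acyl substitution, forming the O1–C2 bond. The C5 stereocentre is set under enzyme control: an (S)-selective enzyme picked by screening holds the linear chain and the alkenyl diester in different pockets and delivers hydride to a single face, and because the racemic lactol carbon becomes planar on ring opening all material should converge on one enantiomer. The step needs 1,2- over 1,4-reduction, no reduction of the remote carbonyl and a cis hydroxy acid: a ketoreductase has no ene-reductase activity, the methyl ketone is masked as the dioxolane, the tert-butyl ester resists esterases and could only close a four-membered ring, and the furan origin fixes the acyl group cis to the free carboxyl.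

Step 9
Reactants: 19 tert-butyl (2S)-4-methyl-5-oxo-2-[13-(2-methyl-1,3-dioxolan-2-yl)tridecyl]-2,5-dihydrofuran-3-carboxylate; 20 water
Product: 21 (2S)-4-methyl-5-oxo-2-(14-oxopentadecyl)-2,5-dihydrofuran-3-carboxylic acid
Conditions: CF3CO2H/H2O (9:1), CH2Cl2, 0 °C → rt
Reagents that add atoms: water, O
Why: Acidolysis of the tert-butyl ester (loss of isobutene via the tert-butyl cation) and acid-catalysed hydrolysis of the dioxolane proceed together in aqueous CF3CO2H, while the butenolide and its C5 stereocentre, which is labile only to base, should be untouched.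

Compound list
1 | ω-pentadecalactone (oxacyclohexadecan-2-one) | O=C1CCCCCCCCCCCCCCO1 | starting material
2 | N,O-dimethylhydroxylamine hydrochloride | CNOC.Cl | starting material
3 | 15-hydroxy-N-methoxy-N-methylpentadecanamide | CON(C)C(=O)CCCCCCCCCCCCCCO | intermediate
4 | methylmagnesium bromide | C[Mg]Br | starting material
5 | 16-hydroxyhexadecan-2-one | CC(=O)CCCCCCCCCCCCCCO | intermediate
6 | ethylene glycol | OCCO | starting material
7 | 14-(2-methyl-1,3-dioxolan-2-yl)tetradecan-1-ol | CC1(OCCO1)CCCCCCCCCCCCCCO | intermediate
8 | 14-(2-methyl-1,3-dioxolan-2-yl)tetradecanal | CC1(OCCO1)CCCCCCCCCCCCCC=O | intermediate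
9 | tert-butyl diazoacetate | CC(C)(C)OC(=O)C=[N+]=[N-] | starting material
10 | tert-butyl 16-(2-methyl-1,3-dioxolan-2-yl)-3-oxohexadecanoate | CC1(OCCO1)CCCCCCCCCCCCCC(=O)CC(=O)OC(C)(C)C | intermediate
11 | chloroacetone | CC(=O)CCl | starting material
12 | tert-butyl 4-hydroxy-4-methyl-2-[13-(2-methyl-1,3-dioxolan-2-yl)tridecyl]-4,5-dihydrofuran-3-carboxylate (racemic) | CC1(OCCO1)CCCCCCCCCCCCCC2=C(C(=O)OC(C)(C)C)C(C)(O)CO2 | intermediate (not isolated)
13 | tert-butyl 4-methyl-2-[13-(2-methyl-1,3-dioxolan-2-yl)tridecyl]furan-3-carboxylate | CC1(OCCO1)CCCCCCCCCCCCCc2occ(C)c2C(=O)OC(C)(C)C | intermediate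
14 | dioxygen | O=O | starting material
15 | tert-butyl 5-methyl-1-[13-(2-methyl-1,3-dioxolan-2-yl)tridecyl]-2,3,7-trioxabicyclo[2.2.1]hept-5-ene-6-carboxylate (racemic) | CC1(OCCO1)CCCCCCCCCCCCCC23OOC(O2)C(C)=C3C(=O)OC(C)(C)C | intermediate (not isolated)
16 | tert-butyl 2-hydroxy-4-methyl-5-oxo-2-[13-(2-methyl-1,3-dioxolan-2-yl)tridecyl]-2,5-dihydrofuran-3-carboxylate (racemic lactol) | CC1(OCCO1)CCCCCCCCCCCCCC2(O)OC(=O)C(C)=C2C(=O)OC(C)(C)C | intermediate
17 | (2E)-3-(tert-butoxycarbonyl)-2-methyl-17-(2-methyl-1,3-dioxolan-2-yl)-4-oxoheptadec-2-enoic acid | CC1(OCCO1)CCCCCCCCCCCCCC(=O)/C(C(=O)OC(C)(C)C)=C(/C)C(=O)O | intermediate (not isolated)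
18 | (2E,4S)-3-(tert-butoxycarbonyl)-4-hydroxy-2-methyl-17-(2-methyl-1,3-dioxolan-2-yl)heptadec-2-enoic acid | CC1(OCCO1)CCCCCCCCCCCCC[C@H](O)/C(C(=O)OC(C)(C)C)=C(/C)C(=O)O | intermediate (not isolated)
19 | tert-butyl (2S)-4-methyl-5-oxo-2-[13-(2-methyl-1,3-dioxolan-2-yl)tridecyl]-2,5-dihydrofuran-3-carboxylate | CC1(OCCO1)CCCCCCCCCCCCC[C@@H]2OC(=O)C(C)=C2C(=O)OC(C)(C)C | intermediate
20 | water | O | starting material
21 | (2S)-4-methyl-5-oxo-2-(14-oxopentadecyl)-2,5-dihydrofuran-3-carboxylic acid | CC(=O)CCCCCCCCCCCCC[C@@H]1OC(=O)C(C)=C1C(=O)O | target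

Total step count: 9. Longest linear sequence: 9 steps, from 1 to 21.

Steps most likely to fail

Step 8. The hindered alkenyl ketone may not be accepted by any enzyme of the panel, or hydride delivery may be poorly face-selective. The fallback sets out from 16. Alkylation of its ring-opened carboxylate (MeI, K2CO3, DMF, rt) should give methyl (2E)-3-(tert-butoxycarbonyl)-2-methyl-17-(2-methyl-1,3-dioxolan-2-yl)-4-oxoheptadec-2-enoate F1. Corey–Bakshi–Shibata reduction of this enone ((R)-2-methyl-CBS-oxazaborolidine, catecholborane, PhMe, −78 °C, the alkenyl group acting as the large substituent) should give methyl (2E,4S)-3-(tert-butoxycarbonyl)-4-hydroxy-2-methyl-17-(2-methyl-1,3-dioxolan-2-yl)heptadec-2-enoate F2. Warming F2 with PPTS (cat.) should lactonise it with loss of methanol and so return to the route at 19.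

Step 6. Carbon alkylation of the keto ester at the CH2Cl carbon may compete with the aldol pathway and lead to the isomeric 5-methylfuran, pyridine may consume chloroacetone by quaternisation, and dehydration may stall. The fallback sets out from 10. Regitz diazo transfer (4-acetamidobenzenesulfonyl azide, Et3N, MeCN) should give tert-butyl 2-diazo-16-(2-methyl-1,3-dioxolan-2-yl)-3-oxohexadecanoate F3. Rh2(OAc)4-catalysed decomposition in the presence of ethyl 1-propenyl ether (formal [3+2] addition of the keto carbenoid to the enol ether, the ether carbon ending at C5) should give tert-butyl 5-ethoxy-4-methyl-2-[13-(2-methyl-1,3-dioxolan-2-yl)tridecyl]-4,5-dihydrofuran-3-carboxylate F4. PPTS-catalysed loss of ethanol in warm PhMe should return to the route at 13.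

Step 7. Cycloaddition of singlet oxygen to the ester-deactivated furan may be slow, and the endoperoxide may break down by paths other than the base-induced fragmentation. The fallback sets out from 13. Oxidative ring opening with NBS, NaHCO3 in acetone/H2O at −20 °C should give tert-butyl (2E)-3-methyl-2-[14-(2-methyl-1,3-dioxolan-2-yl)tetradecanoyl]-4-oxobut-2-enoate F5. Pinnick oxidation of its aldehyde (NaClO2, NaH2PO4, 2-methyl-2-butene, t-BuOH/H2O) should give the keto acid, which closes to 16.

Further compounds
F1 | step 8 | methyl (2E)-3-(tert-butoxycarbonyl)-2-methyl-17-(2-methyl-1,3-dioxolan-2-yl)-4-oxoheptadec-2-enoate | CC1(OCCO1)CCCCCCCCCCCCCC(=O)/C(C(=O)OC(C)(C)C)=C(/C)C(=O)OC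
F2 | step 8 | methyl (2E,4S)-3-(tert-butoxycarbonyl)-4-hydroxy-2-methyl-17-(2-methyl-1,3-dioxolan-2-yl)heptadec-2-enoate | CC1(OCCO1)CCCCCCCCCCCCC[C@H](O)/C(C(=O)OC(C)(C)C)=C(/C)C(=O)OC
F3 | step 6 | tert-butyl 2-diazo-16-(2-methyl-1,3-dioxolan-2-yl)-3-oxohexadecanoate | CC1(OCCO1)CCCCCCCCCCCCCC(=O)C(=[N+]=[N-])C(=O)OC(C)(C)C
F4 | step 6 | tert-butyl 5-ethoxy-4-methyl-2-[13-(2-methyl-1,3-dioxolan-2-yl)tridecyl]-4,5-dihydrofuran-3-carboxylate (diastereomer mixture) | CC1(OCCO1)CCCCCCCCCCCCCC2=C(C(=O)OC(C)(C)C)C(C)C(OCC)O2
F5 | step 7 | tert-butyl (2E)-3-methyl-2-[14-(2-methyl-1,3-dioxolan-2-yl)tetradecanoyl]-4-oxobut-2-enoate | CC1(OCCO1)CCCCCCCCCCCCCC(=O)/C(C(=O)OC(C)(C)C)=C(/C)C=O
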